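The route disconnects the aryl–CH2 bond C1–C7 of ring B. In the pentasubstituted ring, C1 is para to the C4 hydroxyl while C3 and C5 carry methoxy groups, so the C4 phenolate is a carbon nucleophile only at C1. The key step unmasks this phenolate with fluoride and lets it displace a primary tosylate at C7 (6-exo-tet), closing the tetralin in one operation. Its precursor is a silyl-protected 3-alkylsyringol whose side chain C7'H(OMe)–C8'H(Me)–C8H(Me)–C7H2OTs comes from catalytic desymmetrisation of meso-2,3-dimethylsuccinic anhydride. The temporary C7' methoxy group is finally exchanged for guaiacol under substrate control.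

Key step: step 7

Remark: lignan numbering is used for atoms (C1–C6 of the pentasubstituted ring, C7, C8, C8', C7'). Compounds 8–14 are carried as mixtures of C7' epimers, because this centre is ionised and reset in step 8. Compounds 1, 3 and 15 are taken as commercial.

Step 1
Reactants: 1 2,6-dimethoxyphenol (syringol)
Product: 2 (2,6-dimethoxyphenoxy)triisopropylsilane
Conditions: TIPSCl, imidazole, DMF, 40 °C
Reagents that add atoms: triisopropylsilyl chloride, CC(C)[Si](Cl)(C(C)C)C(C)C
Why: Imidazole-promoted O-silylation of a phenol gives an ether that should survive organolithium, hydride and acidic methanol and can be removed later by fluoride.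

Step 2
Reactants: 3 meso-2,3-dimethylsuccinic acid
Product: 4 cis-3,4-dimethyloxolane-2,5-dione (meso anhydride)
Conditions: AcCl, 50 °C
Reagents that add atoms: none
Why: Cyclodehydration of a 1,4-diacid through the mixed anhydride, under non-enolising conditions, should keep the cis (meso) relationship of the methyl groups.

Step 3
Reactants: 2 (2,6-dimethoxyphenoxy)triisopropylsilane; 4 cis-3,4-dimethyloxolane-2,5-dione
Product: 7 (2S,3R)-4-[2,4-dimethoxy-3-(triisopropylsilyloxy)phenyl]-2,3-dimethyl-4-oxobutanoic acid, via aryllithium 5 (not isolated), via arylzinc triflate 6 (not isolated)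
Conditions: n-BuLi, THF, 0 °C→rt; Zn(OTf)2, 0 °C; then 4, [Rh(cod)Cl]2 (cat.), TADDOL-derived phosphoramidite (cat., enantiomer chosen for the 2S,3R acid), DMF, 50 °C; 1 M HCl
Reagents that add atoms: none
Why: Directed ortho-lithiation next to a methoxy group, Li→Zn transmetalation and Rh-catalysed enantioselective desymmetrising arylation of the meso anhydride should give the anti keto acid, the ligand selecting the enantiotopic carbonyl and thereby fixing C8 and C8'.

Step 4
Reactants: 7 (2S,3R)-4-[2,4-dimethoxy-3-(triisopropylsilyloxy)phenyl]-2,3-dimethyl-4-oxobutanoic acid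
Product: 9 methyl (2S,3R)-4-[2,4-dimethoxy-3-(triisopropylsilyloxy)phenyl]-4-methoxy-2,3-dimethylbutanoate (C4 epimers), via lactone 8 (not isolated)
Conditions: NaBH4, MeOH, 0 °C; then H2SO4 (excess over borohydride), HC(OMe)3, MeOH, rt
Reagents that add atoms: methanol, CO; trimethyl orthoformate, COC(OC)OC
Why: Borohydride reduction of the aryl ketone, acid lactonisation and orthoester-dependent acidic methanolysis of the benzylic lactone (SN1 at the 2,4-dialkoxybenzylic carbon) should give the γ-methoxy ester, leaving C8 and C8' untouched.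

Step 5
Reactants: 9 methyl (2S,3R)-4-[2,4-dimethoxy-3-(triisopropylsilyloxy)phenyl]-4-methoxy-2,3-dimethylbutanoate
Product: 10 (2S,3R)-4-[2,4-dimethoxy-3-(triisopropylsilyloxy)phenyl]-4-methoxy-2,3-dimethylbutan-1-ol (C4 epimers)
Conditions: LiAlH4, THF, 0 °C; Fieser work-up
Reagents that add atoms: none
Why: Hydride reduction of the methyl ester to the primary alcohol should be fast at 0 °C, and neither the hindered aryl silyl ether nor the benzylic methyl ether is expected to react.

Step 6
Reactants: 10 (2S,3R)-4-[2,4-dimethoxy-3-(triisopropylsilyloxy)phenyl]-4-methoxy-2,3-dimethylbutan-1-ol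
Product: 11 (2S,3R)-4-[2,4-dimethoxy-3-(triisopropylsilyloxy)phenyl]-4-methoxy-2,3-dimethylbutyl 4-methylbenzenesulfonate (C4 epimers)
Conditions: TsCl, Et3N, DMAP (cat.), CH2Cl2, 0 °C→rt
Reagents that add atoms: 4-toluenesulfonyl chloride, Cc1ccc(cc1)S(Cl)(=O)=O
Why: Sulfonylation of the only free hydroxyl turns C7 into the electrophile, while the phenol is still masked, so no O-sulfonylation of the arene can compete.

Step 7
Reactants: 11 (2S,3R)-4-[2,4-dimethoxy-3-(triisopropylsilyloxy)phenyl]-4-methoxy-2,3-dimethylbutyl 4-methylbenzenesulfonate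
Product: 14 (6R,7R)-1,3,8-trimethoxy-6,7-dimethyl-5,6,7,8-tetrahydronaphthalen-2-ol (C8 epimers), via tetrabutylammonium phenolate 12 (not isolated), via cyclohexadienone 13 (not isolated)
Conditions: TBAF (1.05 equiv), THF (0.005 M), 0 °C→60 °C
Reagents that add atoms: none
Why: Fluoride cleaves the aryl O–Si bond and liberates the tetrabutylammonium phenolate 12, whose para carbon C1 attacks C7 in an SN2 displacement of tosylate to give the 2,5-cyclohexadienone 13, which tautomerises to the phenol. The closest known reaction type is the Winstein–Baird intramolecular C-alkylation of phenoxides (Ar2-6 participation), a phenol para-alkylation under basic conditions. The new six-membered carbocycle closes in the 6-exo-tet mode. No stereocentre is created (C7 is a CH2 group and C1 rearomatises), and C8 and C8' are not epimerisable under these conditions. The step needs C- over O-alkylation and C1 over every other carbon: the meta-placed tether cannot bring C7 to O4, C3 and C5 bear methoxy groups, the benzylic oxygen is capped as a methyl ether and no second arene is present. High dilution with one equivalent of fluoride should suppress intermolecular alkylation, fluorination and E2.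

Step 8
Reactants: 14 (6R,7R)-1,3,8-trimethoxy-6,7-dimethyl-5,6,7,8-tetrahydronaphthalen-2-ol; 15 2-methoxyphenol (guaiacol)
Product: 16 (6R,7R,8R)-8-(4-hydroxy-3-methoxyphenyl)-1,3-dimethoxy-6,7-dimethyl-5,6,7,8-tetrahydronaphthalen-2-ol, i.e. (-)-(7'R,8R,8'R)-4,4'-dihydroxy-3,3',5-trimethoxy-2,7'-cyclolignan
Conditions: guaiacol (5 equiv), TfOH (5 mol%), HFIP/CH2Cl2, −20 °C→0 °C
Reagents that add atoms: none
Why: Acid ionises the benzylic methyl ether to a cation stabilised by the C3 and C5 methoxy groups, and Friedel–Crafts alkylation of guaiacol para to its hydroxyl should occur on the face of the half-chair opposite to the two cis methyl groups, which sets C7' as R (7',8'-trans).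

Compound list
1 | 2,6-dimethoxyphenol (syringol) | COc1cccc(OC)c1O | starting material
2 | (2,6-dimethoxyphenoxy)triisopropylsilane | COc1cccc(OC)c1O[Si](C(C)C)(C(C)C)C(C)C | intermediate
3 | meso-2,3-dimethylsuccinic acid | OC(=O)[C@@H](C)[C@@H](C)C(O)=O | starting material
4 | cis-3,4-dimethyloxolane-2,5-dione | O=C1OC(=O)[C@@H](C)[C@H]1C | intermediate
5 | [2,4-dimethoxy-3-(triisopropylsilyloxy)phenyl]lithium | [Li]c1ccc(OC)c(O[Si](C(C)C)(C(C)C)C(C)C)c1OC | intermediate
6 | [2,4-dimethoxy-3-(triisopropylsilyloxy)phenyl]zinc triflate | FC(F)(F)S(=O)(=O)O[Zn]c1ccc(OC)c(O[Si](C(C)C)(C(C)C)C(C)C)c1OC | intermediate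
7 | (2S,3R)-4-[2,4-dimethoxy-3-(triisopropylsilyloxy)phenyl]-2,3-dimethyl-4-oxobutanoic acid | OC(=O)[C@@H](C)[C@@H](C)C(=O)c1ccc(OC)c(O[Si](C(C)C)(C(C)C)C(C)C)c1OC | intermediate
8 | (3S,4R)-5-[2,4-dimethoxy-3-(triisopropylsilyloxy)phenyl]-3,4-dimethyloxolan-2-one (C5 epimers) | O=C1OC(c2ccc(OC)c(O[Si](C(C)C)(C(C)C)C(C)C)c2OC)[C@H](C)[C@@H]1C | intermediate
9 | methyl (2S,3R)-4-[2,4-dimethoxy-3-(triisopropylsilyloxy)phenyl]-4-methoxy-2,3-dimethylbutanoate (C4 epimers) | COC(=O)[C@@H](C)[C@@H](C)C(OC)c1ccc(OC)c(O[Si](C(C)C)(C(C)C)C(C)C)c1OC | intermediate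
10 | (2S,3R)-4-[2,4-dimethoxy-3-(triisopropylsilyloxy)phenyl]-4-methoxy-2,3-dimethylbutan-1-ol (C4 epimers) | OC[C@@H](C)[C@@H](C)C(OC)c1ccc(OC)c(O[Si](C(C)C)(C(C)C)C(C)C)c1OC | intermediate
11 | (2S,3R)-4-[2,4-dimethoxy-3-(triisopropylsilyloxy)phenyl]-4-methoxy-2,3-dimethylbutyl 4-methylbenzenesulfonate (C4 epimers) | Cc1ccc(cc1)S(=O)(=O)OC[C@@H](C)[C@@H](C)C(OC)c1ccc(OC)c(O[Si](C(C)C)(C(C)C)C(C)C)c1OC | intermediate
12 | tetrabutylammonium 2,6-dimethoxy-3-[(2R,3S)-1-methoxy-2,3-dimethyl-4-(tosyloxy)butyl]phenolate | CCCC[N+](CCCC)(CCCC)CCCC.Cc1ccc(cc1)S(=O)(=O)OC[C@@H](C)[C@@H](C)C(OC)c1ccc(OC)c([O-])c1OC | intermediate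
13 | (6R,7R)-1,3,8-trimethoxy-6,7-dimethyl-5,6,7,8-tetrahydronaphthalen-2(4aH)-one | O=C1C(OC)=CC2C[C@@H](C)[C@@H](C)C(OC)C2=C1OC | intermediate
14 | (6R,7R)-1,3,8-trimethoxy-6,7-dimethyl-5,6,7,8-tetrahydronaphthalen-2-ol (C8 epimers) | COC1c2c(cc(OC)c(O)c2OC)C[C@@H](C)[C@H]1C | intermediate
15 | 2-methoxyphenol (guaiacol) | COc1ccccc1O | starting material
16 | (-)-(7'R,8R,8'R)-4,4'-dihydroxy-3,3',5-trimethoxy-2,7'-cyclolignan | COc1cc([C@@H]2c3c(cc(OC)c(O)c3OC)C[C@@H](C)[C@H]2C)ccc1O | target

Total step count: 8. Longest linear sequence: 7 steps (steps 2–8 from 3; equally steps 1 and 3–8 from 1).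

Steps most likely to fail

1. Step 8. Guaiacol may also attack through its carbon para to the methoxy group. The cyclic benzylic cation may in addition lose the C8' proton (E1) to a 1,2-dihydronaphthalene, whose reprotonation would erode the C8' configuration. Fallback (sets out from 10, returns at 16): the aryl group is introduced on the open chain before ring closure. Alcohol 10 is treated with guaiacol and BF3·OEt2 at −60 °C; attack on the acyclic cation anti to the C8 branch (A1,3-strain control) should give the (2S,3S,4R)-diaryl alcohol F6 with the same C7' configuration. Excess TsCl/Et3N/DMAP gives the alkyl/aryl bis-tosylate F7. TBAF then effects the same phenolate para-alkylation, the guaiacyl oxygen staying masked as a sulfonate, to give the O-tosyl cyclolignan F8. KOH/MeOH at reflux cleaves the aryl tosylate to 16. This answers the elimination; a regioisomer at the guaiacol would be removed at the stage of F6 or F7.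

2. Step 3. Transmetalation and acyl transfer of the ortho-methoxy arylzinc may be slow, giving low conversion or poor discrimination of the enantiotopic carbonyls, and the C8' centre next to the new ketone may epimerise. Fallback (sets out from 4 and 2, returns at 9): cinchona-alkaloid-mediated methanolysis of 4 (quinidine or quinine as required, toluene, −55 °C) gives the hemiester (2R,3S)-4-methoxy-2,3-dimethyl-4-oxobutanoic acid F3. Coupling with MeNHOMe·HCl/EDC gives the Weinreb amide F4. The Grignard reagent made from 5 (MgBr2·OEt2, −20 °C) adds to F4 to give the keto ester F5. The conditions of step 4 (NaBH4; then H2SO4, HC(OMe)3, MeOH) convert F5 into 9.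

3. Step 7. E2 elimination of the β-branched tosylate, intermolecular O-alkylation, or participation of the benzylic methoxy oxygen (cyclic oxonium, then a tetrahydrofuran) may outrun C-alkylation at C1. Fallback (sets out from 11, returns at 14): buffered desilylation (TBAF/AcOH, 0 °C) gives the phenol tosylate F1. NBS bromination para to the hydroxyl gives the C1 bromide F2. A nickel-catalysed intramolecular reductive cross-electrophile coupling of the aryl bromide with the alkyl tosylate (NiI2, 4,4'-di-tert-butylbipyridine, Zn, NaI, DMA, 60 °C) closes the same C1–C7 bond to give 14.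

Further compounds
F1 | step 7 | (2S,3R)-4-(3-hydroxy-2,4-dimethoxyphenyl)-4-methoxy-2,3-dimethylbutyl 4-methylbenzenesulfonate | Cc1ccc(cc1)S(=O)(=O)OC[C@@H](C)[C@@H](C)C(OC)c1ccc(OC)c(O)c1OC
F2 | step 7 | (2S,3R)-4-(6-bromo-3-hydroxy-2,4-dimethoxyphenyl)-4-methoxy-2,3-dimethylbutyl 4-methylbenzenesulfonate | Cc1ccc(cc1)S(=O)(=O)OC[C@@H](C)[C@@H](C)C(OC)c1c(Br)cc(OC)c(O)c1OC
F3 | step 3 | (2R,3S)-4-methoxy-2,3-dimethyl-4-oxobutanoic acid | COC(=O)[C@@H](C)[C@@H](C)C(O)=O
F4 | step 3 | methyl (2S,3R)-4-[methoxy(methyl)amino]-2,3-dimethyl-4-oxobutanoate | COC(=O)[C@@H](C)[C@@H](C)C(=O)N(C)OC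
F5 | step 3 | methyl (2S,3R)-4-[2,4-dimethoxy-3-(triisopropylsilyloxy)phenyl]-2,3-dimethyl-4-oxobutanoate | COC(=O)[C@@H](C)[C@@H](C)C(=O)c1ccc(OC)c(O[Si](C(C)C)(C(C)C)C(C)C)c1OC
F6 | step 8 | (2S,3S,4R)-4-[2,4-dimethoxy-3-(triisopropylsilyloxy)phenyl]-4-(4-hydroxy-3-methoxyphenyl)-2,3-dimethylbutan-1-ol | OC[C@@H](C)[C@@H](C)[C@H](c1ccc(O)c(OC)c1)c1ccc(OC)c(O[Si](C(C)C)(C(C)C)C(C)C)c1OC
F7 | step 8 | (2S,3S,4R)-4-[2,4-dimethoxy-3-(triisopropylsilyloxy)phenyl]-4-[3-methoxy-4-(tosyloxy)phenyl]-2,3-dimethylbutyl 4-methylbenzenesulfonate | Cc1ccc(cc1)S(=O)(=O)OC[C@@H](C)[C@@H](C)[C@H](c1ccc(OS(=O)(=O)c2ccc(C)cc2)c(OC)c1)c1ccc(OC)c(O[Si](C(C)C)(C(C)C)C(C)C)c1OC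
F8 | step 8 | 4-[(1R,2R,3R)-7-hydroxy-6,8-dimethoxy-2,3-dimethyl-1,2,3,4-tetrahydronaphthalen-1-yl]-2-methoxyphenyl 4-methylbenzenesulfonate | COc1cc([C@@H]2c3c(cc(OC)c(O)c3OC)C[C@@H](C)[C@H]2C)ccc1OS(=O)(=O)c1ccc(C)cc1
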